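**Retrosynthetic overview**
1. The strategy rests on C2 of the 2,6-diaryl-3,7-dioxabicyclo[3.3.0]octane: the benzylic CH that carries the endo 4-hydroxy-3-methoxyphenyl group and lies between O3 and bridgehead C1 in ring A (C1–C2–O3–C4–C5). It is the carbon of an ArCH2–O ether, into which a carbenoid centred on C1 can insert.
2. Ring B (C1–C8–O7–C6–C5) is therefore carried as a γ-lactone (C8=O): furofuran ⇒ tetrahydrofuran diol ⇒ furofuranone ⇒ α-diazo lactone with a benzyl ether on C4 (C1–C2 disconnection).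
3. The lactone ⇒ trans-aryl paraconic acid ⇒ Evans syn aldol of a succinate imide with 4-O-prenylvanillin (C5–C6 disconnection). The endo aryl enters as a silyl-protected benzyl trichloroacetimidate (O3–C2 disconnection).
4. Ring order: the lactone (masked ring B) first, ring A by C–H insertion, then ring B opened by hydride and reclosed as the ether through O7–C8.

Key step: step 13

Remark: the skeleton is numbered as 3,7-dioxabicyclo[3.3.0]octane (aryl carbons C2 and C6, bridgeheads C1 and C5). The target is read as (1R,2R,5R,6S), with the 4-hydroxy-3-methoxyphenyl group endo at C2 and the prenyloxy aryl group exo at C6.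

**Route**

Step 1
Reactants: 1 vanillin (4-hydroxy-3-methoxybenzaldehyde); 2 prenyl bromide (1-bromo-3-methylbut-2-ene)
Product: 3 4-O-prenylvanillin (3-methoxy-4-(3-methylbut-2-enyloxy)benzaldehyde)
Conditions: K2CO3, DMF, rt
Reagents that add atoms: none
Why: Williamson etherification; the phenoxide displaces the primary allylic bromide by SN2 and O-alkylation is expected to dominate in DMF.

Step 2
Reactants: 4 (S)-4-benzyl-2-oxazolidinone; 5 methyl 4-chloro-4-oxobutanoate
Product: 6 succinate imide methyl 4-[(4S)-4-benzyl-2-oxooxazolidin-3-yl]-4-oxobutanoate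
Conditions: n-BuLi, THF, −78 °C; then 5, −78 → 0 °C
Reagents that add atoms: none
Why: N-acylation of the lithiated oxazolidinone; the acid chloride is far more electrophilic than the methyl ester, which stays intact, and the auxiliary stereocentre is not touched.

Step 3
Reactants: 6 succinate imide; 3 4-O-prenylvanillin
Product: 8 syn-aldol adduct methyl (3S,4S)-3-[(4S)-4-benzyl-2-oxooxazolidine-3-carbonyl]-4-hydroxy-4-[3-methoxy-4-(3-methylbut-2-enyloxy)phenyl]butanoate, via boron Z-enolate 7 (not isolated)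
Conditions: Bu2BOTf (1.1 equiv), iPr2NEt (1.2 equiv), CH2Cl2, 0 °C; then 3, −78 → 0 °C; pH 7 buffer, MeOH, H2O2, 0 °C
Reagents that add atoms: none
Why: Evans syn aldol; soft enolisation gives the Z boron enolate at the imide α-carbon only, and the chair Zimmerman–Traxler transition state with the auxiliary carbonyl turned away from the enolate oxygen exposes the face opposite the benzyl group, which should set both new centres as (3S,4S).

Step 4
Reactants: 8 syn-aldol adduct
Product: 9 lactone imide (4S)-4-benzyl-3-{(2S,3S)-2-[3-methoxy-4-(3-methylbut-2-enyloxy)phenyl]-5-oxotetrahydrofuran-3-carbonyl}oxazolidin-2-one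
Conditions: cat. camphorsulfonic acid, CH2Cl2, 4 Å molecular sieves, rt
Reagents that add atoms: none
Why: acid-catalysed γ-lactonisation (intramolecular transesterification) of the γ-hydroxy methyl ester; no bond to a stereocentre is broken, so the syn aldol relationship becomes the trans arrangement of aryl and acyl groups on the ring, and the benzylic hydroxyl is tied up before any base is used.

Step 5
Reactants: 9 lactone imide
Product: 11 trans-aryl paraconic acid (2S,3S)-2-[3-methoxy-4-(3-methylbut-2-enyloxy)phenyl]-5-oxotetrahydrofuran-3-carboxylic acid, via peroxy acid 10 (not isolated)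
Conditions: LiOH, H2O2, THF/H2O, 0 °C; aq. Na2SO3, 0 °C; then 1 M HCl to pH 2–3
Reagents that add atoms: hydrogen peroxide (OO)
Why: peroxide cleavage of an Evans imide; the hydroperoxide anion attacks the exocyclic carbonyl selectively, sulfite reduces the percarboxylate before acidification so that no peroxy acid meets the prenyl olefin, and any lactone opened by hydroxide should reclose at pH 2–3.

Step 6
Reactants: 11 trans-aryl paraconic acid
Product: 13 hydroxymethyl lactone (4R,5S)-4-(hydroxymethyl)-5-[3-methoxy-4-(3-methylbut-2-enyloxy)phenyl]dihydrofuran-2(3H)-one, via mixed anhydride 12 (not isolated)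
Conditions: i-BuOCOCl, N-methylmorpholine, THF, −15 °C; then NaBH4, THF/H2O, −15 → 0 °C; aq. NH4Cl
Reagents that add atoms: none
Why: reduction of a carboxylic acid through its mixed carbonic anhydride; borohydride attacks the activated acyl carbonyl much faster than the γ-lactone in the cold, no borane is present to hydroborate the prenyl olefin, and a prompt buffered quench limits alkoxide-driven migration of the lactone.

Step 7
Reactants: 1 vanillin
Product: 14 3-methoxy-4-(triisopropylsilyloxy)benzaldehyde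
Conditions: TIPSCl, imidazole, DMF, rt
Reagents that add atoms: triisopropylsilyl chloride, CC(C)[Si](Cl)(C(C)C)C(C)C
Why: silylation of the phenol; the bulky aryl silyl ether is chosen to survive amide base, carbenoid, hydride and NaH and to leave with fluoride at the end.

Step 8
Reactants: 14 3-methoxy-4-(triisopropylsilyloxy)benzaldehyde
Product: 15 [3-methoxy-4-(triisopropylsilyloxy)phenyl]methanol
Conditions: NaBH4, THF/EtOH, 0 °C
Reagents that add atoms: none
Why: borohydride reduction of the aromatic aldehyde to the benzylic alcohol; the hindered aryl silyl ether should tolerate the short, cold treatment.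

Step 9
Reactants: 15 [3-methoxy-4-(triisopropylsilyloxy)phenyl]methanol
Product: 16 3-methoxy-4-(triisopropylsilyloxy)benzyl 2,2,2-trichloroacetimidate
Conditions: Cl3CCN, cat. DBU, CH2Cl2, 0 °C; used promptly
Reagents that add atoms: trichloroacetonitrile, N#CC(Cl)(Cl)Cl
Why: base-catalysed addition of the alcohol to trichloroacetonitrile (imidate formation); the electron-rich imidate is labile and is taken on without storage.

Step 10
Reactants: 13 hydroxymethyl lactone; 16 benzyl trichloroacetimidate
Product: 17 benzyl ether lactone (4R,5S)-4-{[3-methoxy-4-(triisopropylsilyloxy)benzyloxy]methyl}-5-[3-methoxy-4-(3-methylbut-2-enyloxy)phenyl]dihydrofuran-2(3H)-one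
Conditions: cat. camphorsulfonic acid, CH2Cl2, 0 °C → rt
Reagents that add atoms: none
Why: acid-catalysed O-benzylation with a trichloroacetimidate; the protonated imidate releases a stabilised 4-silyloxy-3-methoxybenzyl cation that the primary alcohol captures, and because no alkoxide is formed the lactone cannot migrate to the primary oxygen.

Step 11
Reactants: 17 benzyl ether lactone
Product: 18 α-trifluoroacetyl lactone (4R,5S)-4-{[3-methoxy-4-(triisopropylsilyloxy)benzyloxy]methyl}-5-[3-methoxy-4-(3-methylbut-2-enyloxy)phenyl]-3-(trifluoroacetyl)dihydrofuran-2(3H)-one (C3 epimers and enol form)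
Conditions: LiN(SiMe3)2, THF, −78 °C; CF3CO2CH2CF3, −78 °C; aq. NH4Cl; used crude
Reagents that add atoms: 2,2,2-trifluoroethyl trifluoroacetate, O=C(OCC(F)(F)F)C(F)(F)F
Why: Claisen-type trifluoroacetylation of the lactone lithium enolate, which can form only at the single α-CH2 (C1), activates that carbon for diazo transfer.

Step 12
Reactants: 18 α-trifluoroacetyl lactone
Product: 19 α-diazo lactone (4R,5S)-3-diazo-4-{[3-methoxy-4-(triisopropylsilyloxy)benzyloxy]methyl}-5-[3-methoxy-4-(3-methylbut-2-enyloxy)phenyl]dihydrofuran-2(3H)-one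
Conditions: MsN3, Et3N, H2O (1 equiv), MeCN, rt
Reagents that add atoms: methanesulfonyl azide, CS(=O)(=O)N=[N+]=[N-]
Why: detrifluoroacetylative diazo transfer (Regitz type); the stabilised enolate adds to the sulfonyl azide and the adduct fragments with loss of the trifluoroacetyl group as the N-sulfonyl amide, leaving the diazo group on C1 without touching C5 or C6.

Step 13
Reactants: 19 α-diazo lactone
Product: 20 endo,exo-furofuranone (1S,2R,5R,6S)-2-[3-methoxy-4-(triisopropylsilyloxy)phenyl]-6-[3-methoxy-4-(3-methylbut-2-enyloxy)phenyl]-3,7-dioxabicyclo[3.3.0]octan-8-one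
Conditions: Rh2(OAc)4 (2 mol %), CH2Cl2, reflux, slow addition of 19 (final about 0.005 M)
Reagents that add atoms: none
Why: Rh2(OAc)4 (a divalent rhodium dimer) expels N2 from 19, and the resulting electrophilic rhodium carbenoid at C1 inserts into one benzylic C2–H bond of the ether arm through a concerted, asynchronous three-centre transition state with hydride-transfer character; the closest known reaction type is the intramolecular 1,5 C–H insertion of carbenoids from α-diazo-γ-butyrolactones into benzylic ether C–H bonds, which gives endo,exo-furofuranones. Ring A (C1–C2–O3–C4–C5) closes by C1–C2 bond formation as a five-membered ring (1,5-insertion) and can only be cis-fused to the lactone because the tether is anchored at C5. C1 is therefore fixed relative to the aldol-derived C5 by the cis ring fusion (its descriptor reads S here only because C8 is a carbonyl). C2 is set under kinetic control: of the two diastereotopic benzylic hydrogens, the one transferred should be that which lets the aryl group lie on the concave side over the lactone carbonyl, away from the acetate ligand wall of the departing Rh2 unit on the convex side, so the aryl is expected to end endo. The step needs 1,5 site selectivity and endo selectivity; the first is secured because the C2–H bonds are the only C–H bonds within reach that are activated by an oxygen lone pair (O3) and an electron-rich aryl ring, on an arm held on the lactone face anti to the C6 aryl, and the second by the ligand–aryl repulsion just described. Slow addition at high dilution should hold back bimolecular capture of the carbenoid by the prenyl olefin and carbene dimerisation.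

Step 14
Reactants: 20 endo,exo-furofuranone
Product: 21 tetrahydrofuran diol (S)-{(3R,4R,5R)-4-(hydroxymethyl)-5-[3-methoxy-4-(triisopropylsilyloxy)phenyl]tetrahydrofuran-3-yl}[3-methoxy-4-(3-methylbut-2-enyloxy)phenyl]methanol
Conditions: LiAlH4, THF, 0 °C; aq. potassium sodium tartrate work-up (no acid)
Reagents that add atoms: none
Why: hydride reduction of the lactone to the diol; the C6–O bond is not broken, so C6 keeps its configuration, and the hindered aryl silyl ether and the endo benzylic ether are stable to cold hydride.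

Step 15
Reactants: 21 tetrahydrofuran diol
Product: 22 primary monotosylate {(2R,3R,4R)-4-[(S)-hydroxy(3-methoxy-4-(3-methylbut-2-enyloxy)phenyl)methyl]-2-[3-methoxy-4-(triisopropylsilyloxy)phenyl]tetrahydrofuran-3-yl}methyl 4-methylbenzenesulfonate
Conditions: TsCl (1.1 equiv), Et3N, cat. DMAP, CH2Cl2, −20 → 0 °C
Reagents that add atoms: p-toluenesulfonyl chloride, Cc1ccc(S(Cl)(=O)=O)cc1
Why: selective sulfonylation; the primary hydroxyl on C8 reacts much faster than the hindered secondary benzylic hydroxyl on C6, and any tosylate that already closes to the ether under the amine base is simply carried forward.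

Step 16
Reactants: 22 primary monotosylate
Product: 23 silyl-protected furofuran (1R,2R,5R,6S)-2-[3-methoxy-4-(triisopropylsilyloxy)phenyl]-6-[3-methoxy-4-(3-methylbut-2-enyloxy)phenyl]-3,7-dioxabicyclo[3.3.0]octane
Conditions: NaH, THF, 0 °C → rt
Reagents that add atoms: none
Why: intramolecular Williamson etherification (5-exo-tet); the C6 alkoxide displaces the primary tosylate at C8 and closes ring B (C1–C8–O7–C6–C5) without breaking a bond to any stereocentre, and the absence of acid keeps the kinetically set endo centre C2 from epimerising.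

Step 17
Reactants: 23 silyl-protected furofuran
Product: 24 target CNP0185952.5, (1R,2R,5R,6S)-2-(4-hydroxy-3-methoxyphenyl)-6-[3-methoxy-4-(3-methylbut-2-enyloxy)phenyl]-3,7-dioxabicyclo[3.3.0]octane
Conditions: Bu4NF, AcOH (1:1), THF, 0 °C
Reagents that add atoms: none
Why: fluoride desilylation of the aryl silyl ether; acetic acid buffers the liberated phenoxide so that the para-hydroxybenzylic C2–O3 bond is not opened through a quinone methide, and the prenyl ether is inert.

**Compound list**
1 | vanillin (4-hydroxy-3-methoxybenzaldehyde) | COc1cc(C=O)ccc1O | starting material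
2 | prenyl bromide (1-bromo-3-methylbut-2-ene) | CC(C)=CCBr | starting material
3 | 3-methoxy-4-(3-methylbut-2-enyloxy)benzaldehyde | COc1cc(C=O)ccc1OCC=C(C)C | intermediate
4 | (S)-4-benzyl-2-oxazolidinone | O=C1N[C@@H](Cc2ccccc2)CO1 | starting material
5 | methyl 4-chloro-4-oxobutanoate | COC(=O)CCC(Cl)=O | starting material
6 | methyl 4-[(4S)-4-benzyl-2-oxooxazolidin-3-yl]-4-oxobutanoate | COC(=O)CCC(=O)N1[C@@H](Cc2ccccc2)COC1=O | intermediate
7 | dibutylboron Z-enolate of 6 | COC(=O)C/C=C(\OB(CCCC)CCCC)N1[C@@H](Cc2ccccc2)COC1=O | intermediate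
8 | methyl (3S,4S)-3-[(4S)-4-benzyl-2-oxooxazolidine-3-carbonyl]-4-hydroxy-4-[3-methoxy-4-(3-methylbut-2-enyloxy)phenyl]butanoate | COC(=O)C[C@H](C(=O)N1[C@@H](Cc2ccccc2)COC1=O)[C@H](O)c1ccc(OCC=C(C)C)c(OC)c1 | intermediate
9 | (4S)-4-benzyl-3-{(2S,3S)-2-[3-methoxy-4-(3-methylbut-2-enyloxy)phenyl]-5-oxotetrahydrofuran-3-carbonyl}oxazolidin-2-one | O=C1C[C@H](C(=O)N2[C@@H](Cc3ccccc3)COC2=O)[C@@H](c2ccc(OCC=C(C)C)c(OC)c2)O1 | intermediate
10 | (2S,3S)-2-[3-methoxy-4-(3-methylbut-2-enyloxy)phenyl]-5-oxotetrahydrofuran-3-carboperoxoic acid | O=C1C[C@H](C(=O)OO)[C@@H](c2ccc(OCC=C(C)C)c(OC)c2)O1 | intermediate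
11 | (2S,3S)-2-[3-methoxy-4-(3-methylbut-2-enyloxy)phenyl]-5-oxotetrahydrofuran-3-carboxylic acid | O=C1C[C@H](C(=O)O)[C@@H](c2ccc(OCC=C(C)C)c(OC)c2)O1 | intermediate
12 | isobutyl carbonic mixed anhydride of 11 | O=C1C[C@H](C(=O)OC(=O)OCC(C)C)[C@@H](c2ccc(OCC=C(C)C)c(OC)c2)O1 | intermediate
13 | (4R,5S)-4-(hydroxymethyl)-5-[3-methoxy-4-(3-methylbut-2-enyloxy)phenyl]dihydrofuran-2(3H)-one | O=C1C[C@H](CO)[C@@H](c2ccc(OCC=C(C)C)c(OC)c2)O1 | intermediate
14 | 3-methoxy-4-(triisopropylsilyloxy)benzaldehyde | COc1cc(C=O)ccc1O[Si](C(C)C)(C(C)C)C(C)C | intermediate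
15 | [3-methoxy-4-(triisopropylsilyloxy)phenyl]methanol | COc1cc(CO)ccc1O[Si](C(C)C)(C(C)C)C(C)C | intermediate
16 | 3-methoxy-4-(triisopropylsilyloxy)benzyl 2,2,2-trichloroacetimidate | COc1cc(COC(=N)C(Cl)(Cl)Cl)ccc1O[Si](C(C)C)(C(C)C)C(C)C | intermediate
17 | (4R,5S)-4-{[3-methoxy-4-(triisopropylsilyloxy)benzyloxy]methyl}-5-[3-methoxy-4-(3-methylbut-2-enyloxy)phenyl]dihydrofuran-2(3H)-one | O=C1C[C@H](COCc2ccc(O[Si](C(C)C)(C(C)C)C(C)C)c(OC)c2)[C@@H](c2ccc(OCC=C(C)C)c(OC)c2)O1 | intermediate
18 | 3-trifluoroacetyl derivative of 17 (C3 epimers and enol form) | O=C1C(C(=O)C(F)(F)F)[C@H](COCc2ccc(O[Si](C(C)C)(C(C)C)C(C)C)c(OC)c2)[C@@H](c2ccc(OCC=C(C)C)c(OC)c2)O1 | intermediate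
19 | (4R,5S)-3-diazo-4-{[3-methoxy-4-(triisopropylsilyloxy)benzyloxy]methyl}-5-[3-methoxy-4-(3-methylbut-2-enyloxy)phenyl]dihydrofuran-2(3H)-one | O=C1C(=[N+]=[N-])[C@H](COCc2ccc(O[Si](C(C)C)(C(C)C)C(C)C)c(OC)c2)[C@@H](c2ccc(OCC=C(C)C)c(OC)c2)O1 | intermediate
20 | (1S,2R,5R,6S)-2-[3-methoxy-4-(triisopropylsilyloxy)phenyl]-6-[3-methoxy-4-(3-methylbut-2-enyloxy)phenyl]-3,7-dioxabicyclo[3.3.0]octan-8-one (aryl at C2 endo, aryl at C6 exo) | COc1cc([C@@H]2OC[C@H]3[C@@H]2C(=O)O[C@@H]3c2ccc(OCC=C(C)C)c(OC)c2)ccc1O[Si](C(C)C)(C(C)C)C(C)C | intermediate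
21 | (S)-{(3R,4R,5R)-4-(hydroxymethyl)-5-[3-methoxy-4-(triisopropylsilyloxy)phenyl]tetrahydrofuran-3-yl}[3-methoxy-4-(3-methylbut-2-enyloxy)phenyl]methanol | COc1cc([C@@H]2OC[C@@H]([C@@H]2CO)[C@H](O)c2ccc(OCC=C(C)C)c(OC)c2)ccc1O[Si](C(C)C)(C(C)C)C(C)C | intermediate
22 | primary 4-methylbenzenesulfonate of 21 | COc1cc([C@@H]2OC[C@@H]([C@@H]2COS(=O)(=O)c2ccc(C)cc2)[C@H](O)c2ccc(OCC=C(C)C)c(OC)c2)ccc1O[Si](C(C)C)(C(C)C)C(C)C | intermediate
23 | (1R,2R,5R,6S)-2-[3-methoxy-4-(triisopropylsilyloxy)phenyl]-6-[3-methoxy-4-(3-methylbut-2-enyloxy)phenyl]-3,7-dioxabicyclo[3.3.0]octane | COc1cc([C@@H]2OC[C@H]3[C@@H]2CO[C@@H]3c2ccc(OCC=C(C)C)c(OC)c2)ccc1O[Si](C(C)C)(C(C)C)C(C)C | intermediate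
24 | CNP0185952.5, (1R,2R,5R,6S)-2-(4-hydroxy-3-methoxyphenyl)-6-[3-methoxy-4-(3-methylbut-2-enyloxy)phenyl]-3,7-dioxabicyclo[3.3.0]octane | COc1cc([C@@H]2OC[C@H]3[C@@H]2CO[C@@H]3c2ccc(OCC=C(C)C)c(OC)c2)ccc1O | target

**Step count**
Total: 17 steps. Longest linear sequence: 13 steps (1 → 3 → 8 → 9 → 11 → 13 → 17 → 18 → 19 → 20 → 21 → 22 → 23 → 24).

**Steps most likely to fail**

Step 13. Insertion may be outrun by bimolecular capture of the carbenoid by the nucleophilic prenyl olefin of a second molecule, by carbene dimerisation, or by 1,2-hydride migration from C5 to a butenolide. The fallback removes the olefin from the insertion substrate and adds the prenyl group last; it sets out from 1 and 6 and comes back at 23.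
- Benzylation of 1 (benzyl bromide, K2CO3, DMF) gives 4-benzyloxy-3-methoxybenzaldehyde F1.
- The operations of steps 3 to 5 then give the benzyl-series aldol adduct F2, the lactone imide F3 and, through the peroxy acid F4 formed in the flask, the paraconic acid F5.
- With no olefin present, BH3·SMe2 (THF, 0 °C) reduces the acid directly to the hydroxymethyl lactone F6.
- The operations of steps 10 to 16 lead through the benzyl ether lactone F7, the trifluoroacetyl lactone F8, the diazo lactone F9, the furofuranone F10, the diol F11 and the monotosylate F12 to the benzyl-protected furofuran F13.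
- Hydrogenolysis of the aryl benzyl ether (H2, 10% Pd/C, EtOAc, stopped at one equivalent of uptake) gives the exo-aryl phenol F14.
- Alkylation of F14 with 2 (K2CO3, acetone) gives 23.

Step 10. Ionisation of the very electron-rich imidate may outpace its capture by the alcohol (self-alkylation, rearrangement to the N-benzyl trichloroacetamide), or the acid may promote lactone migration. The fallback forms the same O3–C2 bond by reductive etherification; it sets out from 13 and 14 and comes back at 17. Silylation of 13 (TMSCl, Et3N, CH2Cl2) gives the trimethylsilyl ether F15. Treatment of F15 with aldehyde 14 and Et3SiH under catalytic TMSOTf (CH2Cl2, −78 °C) reduces the oxocarbenium ion formed from the two partners and should give 17.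

Step 15. Site selectivity in the sulfonylation may be lost; activation of the electron-rich benzylic hydroxyl would allow ionisation at C6 with elimination or scrambling. The fallback is a direct Mitsunobu cyclodehydration, which sets out from 21 and comes back at 23 without passing through 22. With PPh3 and diisopropyl azodicarboxylate (THF, 0 °C) the oxyphosphonium ion should form at the less hindered primary oxygen and be displaced by the C6 hydroxyl. The detour makes no compound outside the list (entry F0).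

**Further compounds**
F1 | step 13 | 4-benzyloxy-3-methoxybenzaldehyde | COc1cc(C=O)ccc1OCc1ccccc1
F2 | step 13 | methyl (3S,4S)-3-[(4S)-4-benzyl-2-oxooxazolidine-3-carbonyl]-4-(4-benzyloxy-3-methoxyphenyl)-4-hydroxybutanoate | COC(=O)C[C@H](C(=O)N1[C@@H](Cc2ccccc2)COC1=O)[C@H](O)c1ccc(OCc2ccccc2)c(OC)c1
F3 | step 13 | (4S)-4-benzyl-3-[(2S,3S)-2-(4-benzyloxy-3-methoxyphenyl)-5-oxotetrahydrofuran-3-carbonyl]oxazolidin-2-one | O=C1C[C@H](C(=O)N2[C@@H](Cc3ccccc3)COC2=O)[C@@H](c2ccc(OCc3ccccc3)c(OC)c2)O1
F4 | step 13 | (2S,3S)-2-(4-benzyloxy-3-methoxyphenyl)-5-oxotetrahydrofuran-3-carboperoxoic acid | O=C1C[C@H](C(=O)OO)[C@@H](c2ccc(OCc3ccccc3)c(OC)c2)O1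
F5 | step 13 | (2S,3S)-2-(4-benzyloxy-3-methoxyphenyl)-5-oxotetrahydrofuran-3-carboxylic acid | O=C1C[C@H](C(=O)O)[C@@H](c2ccc(OCc3ccccc3)c(OC)c2)O1
F6 | step 13 | (4R,5S)-5-(4-benzyloxy-3-methoxyphenyl)-4-(hydroxymethyl)dihydrofuran-2(3H)-one | O=C1C[C@H](CO)[C@@H](c2ccc(OCc3ccccc3)c(OC)c2)O1
F7 | step 13 | (4R,5S)-5-(4-benzyloxy-3-methoxyphenyl)-4-{[3-methoxy-4-(triisopropylsilyloxy)benzyloxy]methyl}dihydrofuran-2(3H)-one | O=C1C[C@H](COCc2ccc(O[Si](C(C)C)(C(C)C)C(C)C)c(OC)c2)[C@@H](c2ccc(OCc3ccccc3)c(OC)c2)O1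
F8 | step 13 | 3-trifluoroacetyl derivative of F7 (C3 epimers and enol form) | O=C1C(C(=O)C(F)(F)F)[C@H](COCc2ccc(O[Si](C(C)C)(C(C)C)C(C)C)c(OC)c2)[C@@H](c2ccc(OCc3ccccc3)c(OC)c2)O1
F9 | step 13 | 3-diazo derivative of F7 | O=C1C(=[N+]=[N-])[C@H](COCc2ccc(O[Si](C(C)C)(C(C)C)C(C)C)c(OC)c2)[C@@H](c2ccc(OCc3ccccc3)c(OC)c2)O1
F10 | step 13 | (1S,2R,5R,6S)-6-(4-benzyloxy-3-methoxyphenyl)-2-[3-methoxy-4-(triisopropylsilyloxy)phenyl]-3,7-dioxabicyclo[3.3.0]octan-8-one | COc1cc([C@@H]2OC[C@H]3[C@@H]2C(=O)O[C@@H]3c2ccc(OCc3ccccc3)c(OC)c2)ccc1O[Si](C(C)C)(C(C)C)C(C)C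
F11 | step 13 | (S)-(4-benzyloxy-3-methoxyphenyl){(3R,4R,5R)-4-(hydroxymethyl)-5-[3-methoxy-4-(triisopropylsilyloxy)phenyl]tetrahydrofuran-3-yl}methanol | COc1cc([C@@H]2OC[C@@H]([C@@H]2CO)[C@H](O)c2ccc(OCc3ccccc3)c(OC)c2)ccc1O[Si](C(C)C)(C(C)C)C(C)C
F12 | step 13 | primary 4-methylbenzenesulfonate of F11 | COc1cc([C@@H]2OC[C@@H]([C@@H]2COS(=O)(=O)c2ccc(C)cc2)[C@H](O)c2ccc(OCc3ccccc3)c(OC)c2)ccc1O[Si](C(C)C)(C(C)C)C(C)C
F13 | step 13 | (1R,2R,5R,6S)-6-(4-benzyloxy-3-methoxyphenyl)-2-[3-methoxy-4-(triisopropylsilyloxy)phenyl]-3,7-dioxabicyclo[3.3.0]octane | COc1cc([C@@H]2OC[C@H]3[C@@H]2CO[C@@H]3c2ccc(OCc3ccccc3)c(OC)c2)ccc1O[Si](C(C)C)(C(C)C)C(C)C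
F14 | step 13 | (1R,2R,5R,6S)-6-(4-hydroxy-3-methoxyphenyl)-2-[3-methoxy-4-(triisopropylsilyloxy)phenyl]-3,7-dioxabicyclo[3.3.0]octane | COc1cc([C@@H]2OC[C@H]3[C@@H]2CO[C@@H]3c2ccc(O)c(OC)c2)ccc1O[Si](C(C)C)(C(C)C)C(C)C
F15 | step 10 | (4R,5S)-5-[3-methoxy-4-(3-methylbut-2-enyloxy)phenyl]-4-[(trimethylsilyloxy)methyl]dihydrofuran-2(3H)-one | O=C1C[C@H](CO[Si](C)(C)C)[C@@H](c2ccc(OCC=C(C)C)c(OC)c2)O1
F0 | step 15 | none | none
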